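**Assumption:** Rigidin C has no stereocentre and no stereogenic double bond, so the given SMILES defines one achiral compound and no stereocontrol is needed.

## Retrosynthetic overview

1. Building blocks: 2-bromo-1-(4-hydroxyphenyl)ethan-1-one 1 (turned into azido ketone 2), vanillin 3 (condensed with 2 to the α-azido enone 4) and 6-aminouracil 5, which brings the finished pyrimidinedione ring.
2. Key disconnection: the pyrrole N7–C6 bond, closed last inside azido ketone adduct 6. Loss of N2 gives imino ketone 7, the uracil 6-NH2 adds to the imine carbon (cyclic aminal 8), and loss of NH3 gives the target 9.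
3. Second disconnection: C4a–C5, from conjugate addition of C5 of 5 to the β-carbon of 4.
4. Remaining disconnections: the C=C bond of 4 (Knoevenagel condensation) and the C–N3 bond of 2 (SN2).
5. Ring order: the pyrimidinedione ring is bought; the pyrrole ring is the only ring made, in the last step. No protecting group and no external oxidant are used (the azide is the internal oxidant).

## Route

Step 1
Reactants: 1 2-bromo-1-(4-hydroxyphenyl)ethan-1-one
Product: 2 2-azido-1-(4-hydroxyphenyl)ethan-1-one
Conditions: NaN3 (1.2 equiv), acetone/H2O 4:1, 0 °C → rt; keep below 40 °C, use as a solution or freshly crystallised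
Reagents that add atoms: sodium azide, [Na+].[N-]=[N+]=[N-]
Why: SN2 displacement of an α-bromo ketone by azide is very fast, and azide (HN3 pKa 4.7) is too weak a base to form the phenoxide, so the free phenol does not self-alkylate; no stereocentre is formed.

Step 2
Reactants: 2 2-azido-1-(4-hydroxyphenyl)ethan-1-one; 3 vanillin
Product: 4 (Z)-2-azido-3-(4-hydroxy-3-methoxyphenyl)-1-(4-hydroxyphenyl)prop-2-en-1-one
Conditions: piperidine (20 mol%), AcOH (20 mol%), EtOH, 4 Å molecular sieves, 0 °C → rt, dark
Reagents that add atoms: none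
Why: Knoevenagel-type aldol condensation of an α-azido ketone with an aromatic aldehyde under buffered piperidinium acetate (iminium activation of vanillin, mild enough to avoid base-induced N2 loss) gives the α-azidovinyl ketone as the more stable Z isomer (aryl trans to aroyl); the geometry is lost in step 3.

Step 3
Reactants: 4 (Z)-2-azido-3-(4-hydroxy-3-methoxyphenyl)-1-(4-hydroxyphenyl)prop-2-en-1-one; 5 6-aminouracil
Product: 9 rigidin C, via azido ketone adduct 6 (not isolated), via imino ketone 7 (not isolated), via cyclic aminal 8 (not isolated)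
Conditions: CF3SO3H (10 mol%), (CF3)2CHOH (HFIP), 30 °C, dark; evaporate; then Et3N (3 equiv), DMSO, 25 → 90 °C
Reagents that add atoms: none
Why: Proposed new method: a redox-neutral denitrogenative aza-annulation in which acid in HFIP converts enone 4 into a para-hydroxybenzyl-stabilised hydroxyallyl cation that is captured at its β-carbon by the enamine carbon C5 of 5 (Friedel–Crafts-type conjugate addition) to give 6, after which Et3N removes the proton α to C=O and N3 and the carbanion expels N2 to give the electrophilic N–H imino ketone 7 (the azide acts as an internal two-electron oxidant that turns the α-carbon from nucleophile into electrophile), the neighbouring 6-NH2 adds 5-exo-trig to the imine carbon to form the key N7–C6 bond in aminal 8, and loss of NH3 with a C5–H shift gives the aromatic pyrrole of 9, so the stereocentres of 6 to 8 never matter; the 30 °C dark addition keeps 4 from opening to the 2H-azirine, which would lead to the regioisomer; closest known reaction types are the Cu(NTf2)2-catalysed (divalent copper) 1,4-addition of 1,3-dicarbonyl compounds to vinyl azides with N2 loss and condensation to NH-pyrroles, and the amine-induced N2 loss of α-azido ketones to α-imino ketones.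

## Compound list

1 | 2-bromo-1-(4-hydroxyphenyl)ethan-1-one | O=C(CBr)c1ccc(O)cc1 | starting material
2 | 2-azido-1-(4-hydroxyphenyl)ethan-1-one | [N-]=[N+]=NCC(=O)c1ccc(O)cc1 | intermediate
3 | vanillin (4-hydroxy-3-methoxybenzaldehyde) | COc1cc(C=O)ccc1O | starting material
4 | (Z)-2-azido-3-(4-hydroxy-3-methoxyphenyl)-1-(4-hydroxyphenyl)prop-2-en-1-one | COc1cc(/C=C(\N=[N+]=[N-])C(=O)c2ccc(O)cc2)ccc1O | intermediate
5 | 6-aminouracil (6-aminopyrimidine-2,4(1H,3H)-dione) | Nc1cc(=O)[nH]c(=O)[nH]1 | starting material
6 | 6-amino-5-[2-azido-1-(4-hydroxy-3-methoxyphenyl)-3-(4-hydroxyphenyl)-3-oxopropyl]pyrimidine-2,4(1H,3H)-dione (racemic, both diastereomers, no descriptor assigned) | COc1cc(C(C(N=[N+]=[N-])C(=O)c2ccc(O)cc2)c2c(N)[nH]c(=O)[nH]c2=O)ccc1O | intermediate (not isolated)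
7 | 6-amino-5-[1-(4-hydroxy-3-methoxyphenyl)-3-(4-hydroxyphenyl)-2-imino-3-oxopropyl]pyrimidine-2,4(1H,3H)-dione (racemic) | COc1cc(C(C(=N)C(=O)c2ccc(O)cc2)c2c(N)[nH]c(=O)[nH]c2=O)ccc1O | intermediate (not isolated)
8 | 6-amino-6-(4-hydroxybenzoyl)-5-(4-hydroxy-3-methoxyphenyl)-5,6-dihydro-1H-pyrrolo[2,3-d]pyrimidine-2,4(3H,7H)-dione (racemic, both diastereomers) | COc1cc(C2c3c(NC2(N)C(=O)c2ccc(O)cc2)[nH]c(=O)[nH]c3=O)ccc1O | intermediate (not isolated)
9 | rigidin C, 6-(4-hydroxybenzoyl)-5-(4-hydroxy-3-methoxyphenyl)-1H-pyrrolo[2,3-d]pyrimidine-2,4(3H,7H)-dione | COc1cc(-c2c(C(=O)c3ccc(O)cc3)[nH]c3[nH]c(=O)[nH]c(=O)c23)ccc1O | target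

## Summary

Total step count: 3.
Longest linear sequence: 3 steps (1 → 2 → 4 → 9).

## Steps most likely to fail, with fallbacks

**Step 3 (the proposed new step).** Three things can go wrong. The 6-NH2 of adduct 6 may condense with the aryl ketone instead, closing a six-membered ring to a 6-aminopyrido[2,3-d]pyrimidine. Enone 4 may open to the 2H-azirine if warmed before it is consumed, which leads to the 6-aryl-5-aroyl regioisomer. The conjugate addition to the electron-rich enone may be slow.

The fallback uses known chemistry, sets out from azide 2 and vanillin 3, and comes back at 9. Azide 2 is hydrogenated (H2, 10% Pd/C, HCl, EtOH) to 2-amino-1-(4-hydroxyphenyl)ethan-1-one hydrochloride F1. This is N-mesylated (MsCl 1.0 equiv, pyridine, 0 °C) to N-[2-(4-hydroxyphenyl)-2-oxoethyl]methanesulfonamide F2. The known three-component pyrrole synthesis of F2 with vanillin 3 and 2-cyanoacetamide (K2CO3, EtOH, reflux; Knoevenagel condensation, Michael addition, N-attack on the nitrile, loss of methanesulfinate) gives 2-amino-5-(4-hydroxybenzoyl)-4-(4-hydroxy-3-methoxyphenyl)-1H-pyrrole-3-carboxamide F3. The known closure of 2-aminopyrrole-3-carboxamides with oxalyl chloride (diglyme, 120 °C, then aqueous NaHCO3) builds the pyrimidinedione ring and gives 9.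

**Step 2.** Vanillin is a weak electrophile because of its para-hydroxyl, and azido ketone 2 can lose N2 under amine base before it condenses.

The fallback masks the vanillin hydroxyl; it sets out from 3 and comes back at 4. Vanillin 3 is silylated (i-Pr3SiCl, imidazole, DMF) to 3-methoxy-4-[(triisopropylsilyl)oxy]benzaldehyde F4, which now behaves like an ordinary alkoxybenzaldehyde. The same piperidinium acetate condensation with 2 gives (Z)-2-azido-1-(4-hydroxyphenyl)-3-{3-methoxy-4-[(triisopropylsilyl)oxy]phenyl}prop-2-en-1-one F5. Buffered fluoride (Bu4NF, AcOH, THF, 0 °C) removes the silyl group and gives 4.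

**Step 1.** Any phenoxide formed would alkylate a second molecule of bromo ketone 1, and azido ketone 2 may decompose on concentration.

The fallback keeps the phenol masked under acid-only conditions; it sets out from 1 and comes back at 2. Bromo ketone 1 is treated with 3,4-dihydro-2H-pyran and catalytic pyridinium p-toluenesulfonate in CH2Cl2 to give 2-bromo-1-[4-(tetrahydro-2H-pyran-2-yloxy)phenyl]ethan-1-one F6 (racemic). NaN3 in acetone/H2O gives 2-azido-1-[4-(tetrahydro-2H-pyran-2-yloxy)phenyl]ethan-1-one F7 (racemic). Methanolysis (pyridinium p-toluenesulfonate, MeOH, 40 °C) releases 2.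

## Further compounds

F1 | step 3 | 2-amino-1-(4-hydroxyphenyl)ethan-1-one hydrochloride | Cl.NCC(=O)c1ccc(O)cc1
F2 | step 3 | N-[2-(4-hydroxyphenyl)-2-oxoethyl]methanesulfonamide | CS(=O)(=O)NCC(=O)c1ccc(O)cc1
F3 | step 3 | 2-amino-5-(4-hydroxybenzoyl)-4-(4-hydroxy-3-methoxyphenyl)-1H-pyrrole-3-carboxamide | COc1cc(-c2c(C(N)=O)c(N)[nH]c2C(=O)c2ccc(O)cc2)ccc1O
F4 | step 2 | 3-methoxy-4-[(triisopropylsilyl)oxy]benzaldehyde | COc1cc(C=O)ccc1O[Si](C(C)C)(C(C)C)C(C)C
F5 | step 2 | (Z)-2-azido-1-(4-hydroxyphenyl)-3-{3-methoxy-4-[(triisopropylsilyl)oxy]phenyl}prop-2-en-1-one | COc1cc(/C=C(\N=[N+]=[N-])C(=O)c2ccc(O)cc2)ccc1O[Si](C(C)C)(C(C)C)C(C)C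
F6 | step 1 | 2-bromo-1-[4-(tetrahydro-2H-pyran-2-yloxy)phenyl]ethan-1-one (racemic) | O=C(CBr)c1ccc(OC2CCCCO2)cc1
F7 | step 1 | 2-azido-1-[4-(tetrahydro-2H-pyran-2-yloxy)phenyl]ethan-1-one (racemic) | [N-]=[N+]=NCC(=O)c1ccc(OC2CCCCO2)cc1
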